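**Retrosynthetic overview**

1. The last bond made is C8–C9, vinyl CH to allylic CH2 (chain numbered C1 = ester carbonyl to C10 = CH2 on the central furan). It is formed by nickel-electrocatalytic decarboxylative alkenylation of the N-hydroxyphthalimide ester of 3-[5-(furan-3-ylmethyl)furan-3-yl]propanoic acid with methyl (3R,7E)-8-iodo-3,7-dimethyloct-7-enoate.
2. Enabling feature: C9 is a primary CH2 two carbons from C4 of the central 2,4-disubstituted furan, so it is the α-carbon of a 3-(furan-3-yl)propanoic acid and gives an unstabilised primary radical. C8 is the H-bearing end of the isolated trisubstituted C7=C8 alkene, so it is the terminal carbon of a 1-alkyne. Both furan rings are oxidation-labile but reduction-stable, which a cathodic, base-free coupling respects.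
3. Iodide half: crossed Kolbe electrolysis of chiral-pool methyl hydrogen (R)-3-methylglutarate (source of C3) with pent-4-ynoic acid, then Zr-catalysed methylalumination/iodinolysis (sets 7E).
4. Acid half: furan-3-yllithium plus 4-bromofuran-2-carbaldehyde, ionic deoxygenation, Negishi coupling with a zinc homoenolate, saponification, N-hydroxyphthalimide activation.
5. Rings: none is formed; both furan rings are bought intact.

Key step: step 8

Remark: the (R)-half-ester of 3-methylglutaric acid, 4-bromofuran-2-carbaldehyde and the THF solution of (3-ethoxy-3-oxopropyl)zinc bromide are assumed to be purchasable. The descriptor at the methyl-bearing carbon stays R in every route compound because CH2CO2Me always outranks the other chain.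

**Route**

Step 1
Reactants: 1 methyl hydrogen (R)-3-methylglutarate; 2 pent-4-ynoic acid
Product: 3 methyl (3R)-3-methyloct-7-ynoate
Conditions: 2 (4 equiv), NaOMe (5 mol % of total acid), MeOH, Pt anode/Pt cathode, undivided cell, constant current (high current density), 35–45 °C
Reagents that add atoms: none
Why: Crossed Kolbe electrolysis: anodic decarboxylation of both carboxylates should give the primary radicals MeO2C-CH2-CH(Me)-CH2• and •CH2CH2C≡CH, which pair at the electrode, the excess of cheap 2 steering the statistical mixture to the cross product, and C3 is taken over unchanged from 1 because the radical sits on the neighbouring CH2 and no bond to C3 is broken.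

Step 2
Reactants: 3 methyl (3R)-3-methyloct-7-ynoate
Product: 5 methyl (3R,7E)-8-iodo-3,7-dimethyloct-7-enoate, via alkenyldimethylalane 4 (not isolated)
Conditions: Me3Al (3 equiv), Cp2ZrCl2 (20 mol %), H2O (1 equiv), CH2Cl2, −23 °C; then I2, THF, −23 → 0 °C
Reagents that add atoms: trimethylaluminium, C[Al](C)C; iodine, II
Why: Negishi zirconium-catalysed carboalumination (water-accelerated variant) should add Me–Al syn across the terminal alkyne with aluminium on C8, and iodinolysis of the C–Al bond with retention then gives the 7E iodide (CH3 cis to I), while at −23 °C the methyl ester is only complexed by Me3Al and no stereocentre is formed or touched.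

Step 3
Reactants: 6 3-bromofuran; 7 4-bromofuran-2-carbaldehyde
Product: 9 (4-bromofuran-2-yl)(furan-3-yl)methanol (racemic), via furan-3-yllithium 8 (not isolated)
Conditions: n-BuLi (1.05 equiv), Et2O, −78 °C; then 7, −78 °C; H2O quench
Reagents that add atoms: none
Why: Bromine–lithium exchange followed by 1,2-addition of the aryllithium to the aldehyde is faster at −78 °C than exchange with the second C–Br bond, and the carbinol centre is formed racemic because it is removed in the next step.

Step 4
Reactants: 9 (4-bromofuran-2-yl)(furan-3-yl)methanol
Product: 10 4-bromo-2-(furan-3-ylmethyl)furan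
Conditions: Et3SiH (3 equiv), TFA (3 equiv), CH2Cl2, −20 → 0 °C
Reagents that add atoms: none
Why: Ionic hydrogenation (Kursanov–Parnes reduction): the carbinol ionises readily to a cation stabilised by both furans, and hydride transfer from the excess silane at low temperature should outrun Friedel–Crafts self-alkylation.

Step 5
Reactants: 10 4-bromo-2-(furan-3-ylmethyl)furan; 11 (3-ethoxy-3-oxopropyl)zinc bromide
Product: 12 ethyl 3-[5-(furan-3-ylmethyl)furan-3-yl]propanoate
Conditions: 11 (1.5 equiv, THF solution), Pd(OAc)2 (2 mol %), SPhos (4 mol %), THF, rt → 50 °C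
Reagents that add atoms: none
Why: Negishi sp2–sp3 coupling of a heteroaryl bromide with an ester-stabilised primary alkylzinc, in which the bulky biarylphosphine favours reductive elimination over β-hydride elimination and the non-basic zinc reagent leaves the bis-furyl CH2 alone.

Step 6
Reactants: 12 ethyl 3-[5-(furan-3-ylmethyl)furan-3-yl]propanoate
Product: 13 3-[5-(furan-3-ylmethyl)furan-3-yl]propanoic acid
Conditions: LiOH·H2O (2 equiv), THF/H2O, rt; then 1 M HCl to pH 3–4, 0 °C
Reagents that add atoms: lithium hydroxide, [Li+].[OH-]
Why: Saponification of an unhindered ethyl ester, with cold and brief acidification that the furans tolerate.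

Step 7
Reactants: 13 3-[5-(furan-3-ylmethyl)furan-3-yl]propanoic acid
Product: 14 1,3-dioxoisoindolin-2-yl 3-[5-(furan-3-ylmethyl)furan-3-yl]propanoate
Conditions: N-hydroxyphthalimide (1.1 equiv), DIC (1.1 equiv), DMAP (10 mol %), CH2Cl2, rt
Reagents that add atoms: N-hydroxyphthalimide, O=C1c2ccccc2C(=O)N1O
Why: Carbodiimide (Steglich-type) esterification converts the acid into an isolable redox-active ester under neutral conditions.

Step 8
Reactants: 14 1,3-dioxoisoindolin-2-yl 3-[5-(furan-3-ylmethyl)furan-3-yl]propanoate; 5 methyl (3R,7E)-8-iodo-3,7-dimethyloct-7-enoate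
Product: 15 methyl (3R,7E)-10-[5-(furan-3-ylmethyl)furan-3-yl]-3,7-dimethyldec-7-enoate
Conditions: 14 (1.5 equiv), 5 (1 equiv), NiCl2·6H2O (20 mol %), 2,2'-bipyridine (20 mol %), AgNO3 (0.3 equiv), DMF, (+)Mg | (−)RVC, undivided cell, constant current, rt
Reagents that add atoms: none
Why: Nickel-electrocatalytic decarboxylative alkenylation: cathodically generated low-valent (bpy)Ni should insert into the C8–I bond of 5 with retention, while one-electron reduction of 14 (at the silver-coated cathode or by Ni(I)) expels phthalimide anion and CO2 and leaves the primary C9 radical, which the alkenyl–Ni(II) species captures before C(sp2)–C(sp3) reductive elimination from Ni(III) forms the C8–C9 bond. The closest known reaction type is this same Ni/bipyridine/silver electroreductive coupling of primary alkyl N-hydroxyphthalimide esters with (E)-trisubstituted alkenyl iodides, used to assemble polyprenyl chains. No ring is closed and no stereocentre is created: the 7E geometry is carried over from 5 because oxidative addition and reductive elimination at the alkenyl carbon are stereoretentive, and C3, five bonds away and never next to a radical, anion or metal, stays R. The step needs cross- over homo-coupling, which the different activation modes of the two partners (two-electron oxidative addition for the sp2 iodide, one-electron reduction for the ester) and the excess of 14 should secure, and it needs the radical to reach nickel unchanged, which the substrate secures because the 2-(furyl)ethyl radical is primary, has no β-leaving group, could only cyclise to three- or four-membered rings and has a degenerate 1,2-furyl shift. The sacrificial magnesium anode keeps the cell reductive throughout, so the two oxidation-prone furans and the doubly furyl-activated CH2 never meet an oxidant or a strong base, and the methyl ester is not reduced at these potentials.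

**Compound list**

1 | methyl hydrogen (R)-3-methylglutarate [(3R)-5-methoxy-3-methyl-5-oxopentanoic acid] | COC(=O)C[C@H](C)CC(=O)O | starting material
2 | pent-4-ynoic acid | OC(=O)CCC#C | starting material
3 | methyl (3R)-3-methyloct-7-ynoate | COC(=O)C[C@H](C)CCCC#C | intermediate
4 | [(1E,6R)-8-methoxy-2,6-dimethyl-8-oxooct-1-en-1-yl]dimethylalumane | COC(=O)C[C@H](C)CCC/C(C)=C/[Al](C)C | intermediate
5 | methyl (3R,7E)-8-iodo-3,7-dimethyloct-7-enoate | COC(=O)C[C@H](C)CCC/C(C)=C/I | intermediate
6 | 3-bromofuran | Brc1ccoc1 | starting material
7 | 4-bromofuran-2-carbaldehyde | O=Cc1cc(Br)co1 | starting material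
8 | furan-3-yllithium | [Li]c1ccoc1 | intermediate
9 | (4-bromofuran-2-yl)(furan-3-yl)methanol (racemic) | OC(c1ccoc1)c1cc(Br)co1 | intermediate
10 | 4-bromo-2-(furan-3-ylmethyl)furan | Brc1coc(Cc2ccoc2)c1 | intermediate
11 | (3-ethoxy-3-oxopropyl)zinc bromide | CCOC(=O)CC[Zn]Br | starting material
12 | ethyl 3-[5-(furan-3-ylmethyl)furan-3-yl]propanoate | CCOC(=O)CCc1coc(Cc2ccoc2)c1 | intermediate
13 | 3-[5-(furan-3-ylmethyl)furan-3-yl]propanoic acid | OC(=O)CCc1coc(Cc2ccoc2)c1 | intermediate
14 | 1,3-dioxoisoindolin-2-yl 3-[5-(furan-3-ylmethyl)furan-3-yl]propanoate | O=C(CCc1coc(Cc2ccoc2)c1)ON1C(=O)c2ccccc2C1=O | intermediate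
15 | methyl (3R,7E)-10-[5-(furan-3-ylmethyl)furan-3-yl]-3,7-dimethyldec-7-enoate | COC(=O)C[C@H](C)CCC/C(C)=C/CCc1coc(Cc2ccoc2)c1 | target

**Step count**

Total step count: 8.
Longest linear sequence: 6 steps (steps 3, 4, 5, 6, 7, 8). The iodide branch is 2 steps (1, 2) before the coupling.

**Steps most likely to fail, with fallbacks**

Step 8. The radical precursor may be consumed off-cycle (direct cathodic reduction of the ester followed by hydrogen abstraction or radical dimerisation) faster than the alkenyl-nickel species intercepts it, or the alkenyl iodide may be dehalogenated or homocoupled. The fallback replaces the radical coupling by a two-electron B-alkyl Suzuki–Miyaura coupling. It sets out from bromide 10 and comes back to the route at 15. Vinylation of 10 with potassium vinyltrifluoroborate (PdCl2(dppf), Et3N, n-PrOH, 80 °C) should give 4-ethenyl-2-(furan-3-ylmethyl)furan F1. Anti-Markovnikov hydroboration with 9-BBN-H (THF, rt) should give 9-{2-[5-(furan-3-ylmethyl)furan-3-yl]ethyl}-9-borabicyclo[3.3.1]nonane F2. F2 would be coupled in the same flask with iodide 5 (PdCl2(dppf), AsPh3, aqueous Cs2CO3, DMF, rt) to form the same C8–C9 bond with retention of the 7E geometry and deliver 15.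

Step 1. Statistical pairing of the two radicals, over-oxidation of the radicals to carbocations, or fouling of the anode by the alkyne may leave too little cross product. The fallback replaces anodic radical pairing by a nickel-catalysed decarboxylative alkyl–alkyl Negishi coupling. It sets out from 1 and comes back to the route at 3.
- Acid 1 is converted (N-hydroxyphthalimide, DIC, CH2Cl2) into 1-(1,3-dioxoisoindolin-2-yl) 5-methyl (3S)-3-methylpentanedioate F3. The descriptor changes only through CIP priorities; no bond at C3 is touched.
- Separately, commercial (4-bromobut-1-yn-1-yl)trimethylsilane is turned with magnesium into [4-(trimethylsilyl)but-3-yn-1-yl]magnesium bromide F4, and with ZnCl2 (0.5 equiv) into bis[4-(trimethylsilyl)but-3-yn-1-yl]zinc F5.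
- Coupling of F3 with F5 (NiCl2·glyme, 4,4'-di-tert-butyl-2,2'-bipyridine, THF/DMF, rt) should give methyl (3R)-3-methyl-8-(trimethylsilyl)oct-7-ynoate F6.
- Desilylation of F6 (K2CO3, MeOH, rt) returns 3.

Step 4. Cationic self-alkylation of the electron-rich furans (Friedel–Crafts oligomerisation) or acid-induced furan ring opening may compete with hydride transfer. The fallback avoids the carbocation and acid altogether. It sets out from carbinol 9 and comes back to the route at 10. Oxidation of 9 with MnO2 (CH2Cl2, rt) should give (4-bromofuran-2-yl)(furan-3-yl)methanone F7. Wolff–Kishner reduction in the Huang-Minlon manner (N2H4·H2O, KOH, diethylene glycol, 120 → 190 °C) proceeds through (4-bromofuran-2-yl)(furan-3-yl)methanone hydrazone F8 and should deliver 10 under purely basic conditions.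

Further compounds
F1 | step 8 | 4-ethenyl-2-(furan-3-ylmethyl)furan | C=Cc1coc(Cc2ccoc2)c1
F2 | step 8 | 9-{2-[5-(furan-3-ylmethyl)furan-3-yl]ethyl}-9-borabicyclo[3.3.1]nonane | C(Cc1coc(Cc2ccoc2)c1)B1C2CCCC1CCC2
F3 | step 1 | 1-(1,3-dioxoisoindolin-2-yl) 5-methyl (3S)-3-methylpentanedioate | COC(=O)C[C@H](C)CC(=O)ON1C(=O)c2ccccc2C1=O
F4 | step 1 | [4-(trimethylsilyl)but-3-yn-1-yl]magnesium bromide | C[Si](C)(C)C#CCC[Mg]Br
F5 | step 1 | bis[4-(trimethylsilyl)but-3-yn-1-yl]zinc | C[Si](C)(C)C#CCC[Zn]CCC#C[Si](C)(C)C
F6 | step 1 | methyl (3R)-3-methyl-8-(trimethylsilyl)oct-7-ynoate | COC(=O)C[C@H](C)CCCC#C[Si](C)(C)C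
F7 | step 4 | (4-bromofuran-2-yl)(furan-3-yl)methanone | O=C(c1ccoc1)c1cc(Br)co1
F8 | step 4 | (4-bromofuran-2-yl)(furan-3-yl)methanone hydrazone | NN=C(c1ccoc1)c1cc(Br)co1
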